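Remark: atom labels C1–C20 follow abietane numbering of the target (ring B = C5, C6, C7, C8, C9, C10; ring C = C8, C9, C11, C12, C13, C14; C1–C3 = propanoic acid chain on C10; C20 = methyl on C10; C4 = central carbon of the isopropenyl group on C5). Bare numbers are compounds. Compounds 1, 8, 14 and all reagents in the Conditions lines are taken as purchased.

## Analysis of the target

Compound 24 is a 3,4-seco-abietane. Cyclohexanone ring B (C5–C10, ketone at C7) is fused through C8 and C9 to a hexasubstituted benzene ring C. Ring A survives only as an isopropenyl group on C5 and a propanoic acid chain on C10. Ring C is a para-hydroquinone with free OH at C11 and C14, a methyl ether at C12 and isopropyl at C13, so its edge C11–C12–C13–C14 reads O, OMe, i-Pr, O. There are two adjacent stereocentres, C5 (S, tertiary) and C10 (S, quaternary and benzylic); methyl and isopropenyl are cis, and the acid chain is trans to isopropenyl. The sensitive groups are the hydroquinone (oxidised to the quinone, fastest in base), the isopropenyl group (protic acid) and the free acid next to an electron-rich arene. The difficulty has three parts: a benzene ring with six different neighbours and three oxygens in two states of protection; a quaternary benzylic centre wedged between that ring and a second stereocentre; and no ring A to relay the C5/C10 relationship. The plan rests on one structural feature: the edge C11(OH)–C12(OMe)–C13(i-Pr)–C14(OH) has exactly the substitution of a 4-hydroxy-3-methoxy-2-isopropylcyclobutenone, and the remaining ring-C atoms C8 and C9 are an alkene of ring B.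

## Retrosynthetic reasoning

**24 to 23.** Only the tert-butyl ester is removed at the end. The acid is carried as this ester because it must survive an organolithium step and be cleaved without protic acid (isopropenyl) or base and air (hydroquinone).

**23 to 20 (key disconnection).** Ring C is taken apart by cutting C8–C14 and re-forming C11–C14, which contracts it to a cyclobutenone attached to C9 of a ring-B enone. The cut is made here because the four carbons C11–C14 then carry their final substituents before the arene exists: the two phenolic oxygens are the two carbonyl oxygens of a cyclobutenedione, the only ether is the one the target keeps, and no phenol protecting group is needed. Forward, 20 must open to a dienylketene and close onto C8, with the hydroxyl turning outward; 20 has no aromatic ring and its ring B can be built by enone chemistry.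

**20 to 19 to 18.** The C7 ketone is taken back to a silyl-protected allylic alcohol. The C9 carbanion needed next cannot coexist with a ketone, and oxidising C7 before aromatisation avoids any oxidation in the presence of a hydroquinone.

**18 to 13 and 16.** The C9–C11 bond is cut to an alkenyl iodide 13 (C9 nucleophile after iodine–lithium exchange) and the cyclobutenedione 16. The forward addition must hit the carbonyl next to the methoxy-bearing carbon, which is the more electrophilic one because the other is a vinylogous ester. This regiochemistry puts C11–OH next to C9 and C14–OH next to C8.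

**16 to 14.** The isopropyl group on C13 is cut from the squarate ester 14, by addition of an isopropyl carbanion and acid-induced loss of one methoxy group.

**13 to 11.** The C9–I bond comes from the C9 ketone of 11. Only C8 carries α-hydrogens, so the alkene can only form as C8=C9.

**11 to 7 and 8.** The C10–C1 bond is cut to the ketone 7 and the acrylate 8. Forward, the chain must enter at the more substituted α-carbon and anti to the isopropenyl group on C5; this creates the quaternary centre with methyl cis to isopropenyl.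

**7 to 5.** The C5–C4 bond is cut to the enone 5 and an isopropenyl copper nucleophile. The silyloxy group on C7 directs the addition to the opposite face and so sets C5.

**5 to 1.** Ring B (C5–C10) and C20 are the ring and methyl of (R)-carvone 1. The isopropenyl group of 1 sits on the carbon that becomes C7, where the target needs oxygen, and is exchanged for oxygen with retention. Its stereocentre is then relayed from C7 to C5 to C10 and erased when C7 becomes the ketone.

## Alternatives that were turned down

**Alternative 1:** Friedel–Crafts closure of ring B at C7–C8 (the textbook route). A pre-formed pentasubstituted arene carrying the quaternary C10 would be cyclised as the acid A1 (or its chloride) onto C8, the only free ring position.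
- The arene with three oxygens in two protection states has to be made first by several aromatic substitution steps.
- The C9–C10 bond to a quaternary carbon must be formed from an aryl nucleophile with an ortho alkoxy group.
- In A1 both carboxyl termini (C3 and C7) can reach C8 through six-membered transition states, so they must be differentiated.
- The acidic cyclisation conditions protonate the isopropenyl group next to a very electron-rich arene.
- Two phenol ethers must finally be removed while the C12 methyl ether stays.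
- Overall there are more steps and more protecting groups than in the chosen route, and the risk is spread over several steps.

**Alternative 2:** Biomimetic scission of ring A at C3–C4. The intact tricyclic 3-ketone A2 would undergo Baeyer–Villiger ring expansion to the lactone A3, followed by eliminative opening to the isopropenyl acid.
- The trans-decalin would fix C5/C10 well, and that is the only gain.
- The whole tricycle with a C3 oxygen must be built (annulation or polyene cyclisation) only to be broken again.
- The peracid step has to distinguish two ketones on an oxidisable arene.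
- The elimination at C4 can give the tetrasubstituted C4=C5 alkene, which destroys the C5 stereocentre, as well as the wanted isopropenyl group.
- Step economy is poor.

**Alternative 3:** Hauser–Kraus-type annulation forming C9–C11 and C8–C14 in one operation. The anion of the sulfonyl butenolide A5 would add to C9 of the enone A4, the C8 enolate would close onto the lactone carbonyl, and loss of sulfinate and tautomerisation would give the hydroquinone with the C7 ketone in place.
- The idea is attractive, but the Michael step must attack a β-carbon next to the quaternary C10.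
- The reaction type is established for benzo-fused donors; the anion of A5 is a stabilised 2-oxidofuran with a leaving group, a poor nucleophile with its own decomposition paths.
- The strong base also meets the α'-protons of A4 and the ester.
- A5 needs its own multistep synthesis.
- Two uncertain events would sit in one step. The chosen route separates them into a sterically tolerant carbonyl addition and a pericyclic closure.

Key step: step 11

## Route

Step 1
Reactants: 1 (R)-(−)-carvone
Product: 3 (1R)-4-methyl-5-oxocyclohex-3-en-1-yl acetate, via methoxy hydroperoxide 2 (not isolated)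
Conditions: O3, CH2Cl2/MeOH, −78 °C; then Ac2O, Et3N, DMAP (cat.), −78 °C → rt
Reagents that add atoms: ozone, [O-][O+]=O; methanol, CO
Why: Ozone attacks the electron-rich 1,1-disubstituted alkene and not the deactivated enone alkene, and methanol traps the carbonyl oxide as 2; acetylation of the hydroperoxide triggers the Criegee rearrangement, in which the ring carbon migrates to oxygen with retention, so the stereocentre of 1 becomes the C7–O centre and the acetyl group of 3 is made of the two remaining side-chain carbons.

Step 2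
Reactants: 3 (1R)-4-methyl-5-oxocyclohex-3-en-1-yl acetate
Product: 4 (5R)-5-hydroxy-2-methylcyclohex-2-en-1-one
Conditions: K2CO3 (cat.), MeOH, 0 °C, short reaction time
Reagents that add atoms: none
Why: Carbonate-catalysed transesterification of a secondary acetate; it is run cold and stopped early because a β-acyloxy enone can lose acetate by E1cB.

Step 3
Reactants: 4 (5R)-5-hydroxy-2-methylcyclohex-2-en-1-one
Product: 5 (5R)-5-[(tert-butyldimethylsilyl)oxy]-2-methylcyclohex-2-en-1-one
Conditions: TBSCl, imidazole, DMF, 0 °C → rt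
Reagents that add atoms: tert-butyldimethylsilyl chloride, CC(C)(C)[Si](C)(C)Cl
Why: Standard silylation; the silyl ether is inert to the organometallic steps, is a poor leaving group, and is bulky enough to direct the next step.

Step 4
Reactants: 5 (5R)-5-[(tert-butyldimethylsilyl)oxy]-2-methylcyclohex-2-en-1-one
Product: 7 (3R,5R)-5-[(tert-butyldimethylsilyl)oxy]-2-methyl-3-(prop-1-en-2-yl)cyclohexan-1-one (both C2 epimers), via silyl enol ether 6 (not isolated)
Conditions: isopropenylMgBr, CuBr·SMe2 (cat.), TMSCl, THF, −78 °C; then 1 M HCl (aq.), THF, 0 °C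
Reagents that add atoms: isopropenylmagnesium bromide, C=C(C)[Mg]Br
Why: Copper-catalysed conjugate addition of a Grignard reagent, accelerated by TMSCl; axial attack anti to the silyloxy group gives the 3,5-trans adduct expected for 5-substituted cyclohexenones and so sets C5; C10 remains an epimer mixture that step 5 funnels into one configuration.

Step 5
Reactants: 7 (3R,5R)-5-[(tert-butyldimethylsilyl)oxy]-2-methyl-3-(prop-1-en-2-yl)cyclohexan-1-one; 8 tert-butyl acrylate
Product: 11 tert-butyl 3-[(1S,2S,4R)-4-[(tert-butyldimethylsilyl)oxy]-1-methyl-6-oxo-2-(prop-1-en-2-yl)cyclohexyl]propanoate, via N-benzyl imine 9 (not isolated), via adduct imine 10 (not isolated)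
Conditions: BnNH2, 4 Å MS, toluene, 50 °C; then 8, THF, 50 °C; then 10% AcOH (aq.), rt
Reagents that add atoms: none
Why: Michael addition of an imine through its more substituted secondary enamine tautomer (aza-ene-type N–H transfer), which alkylates the more substituted α-carbon under neutral conditions; the acrylate attacks C10 axially and anti to the pseudoaxial isopropenyl group on C5, so both C10 epimers of 7 should converge on the isomer with the chain trans and the methyl cis to isopropenyl; hydrolysis returns the ketone.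

Step 6
Reactants: 11 tert-butyl 3-[(1S,2S,4R)-4-[(tert-butyldimethylsilyl)oxy]-1-methyl-6-oxo-2-(prop-1-en-2-yl)cyclohexyl]propanoate
Product: 13 tert-butyl 3-[(1S,4R,6S)-4-[(tert-butyldimethylsilyl)oxy]-2-iodo-1-methyl-6-(prop-1-en-2-yl)cyclohex-2-en-1-yl]propanoate, via N-silyl hydrazone 12 (not isolated)
Conditions: TBSNHNHTBS, Sc(OTf)3 (cat.), neat, 60 °C, volatiles removed; then I2, 1,1,3,3-tetramethylguanidine, THF, 0 °C
Reagents that add atoms: iodine, II
Why: Barton vinyl iodide synthesis in its N-silyl hydrazone variant; the Sc(OTf)3-catalysed condensation avoids free hydrazine and base at the β-silyloxy ketone, and oxidation with iodine and loss of N2 gives the iodoalkene, for which only C8 can supply the hydrogen.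

Step 7
Reactants: 14 dimethyl squarate
Product: 16 3-methoxy-4-(propan-2-yl)cyclobut-3-ene-1,2-dione, via squarate adduct 15 (not isolated)
Conditions: i-PrLi, THF, −78 °C; then (CF3CO)2O, −78 °C → rt
Reagents that add atoms: isopropyllithium, [Li]C(C)C
Why: 1,2-Addition of an organolithium to one carbonyl of the squarate, then anhydride-induced ionisation of the carbinol with loss of one methoxy group; this is the standard entry to 3-alkyl-4-alkoxycyclobutenediones.

Step 8
Reactants: 13 tert-butyl 3-[(1S,4R,6S)-4-[(tert-butyldimethylsilyl)oxy]-2-iodo-1-methyl-6-(prop-1-en-2-yl)cyclohex-2-en-1-yl]propanoate; 16 3-methoxy-4-(propan-2-yl)cyclobut-3-ene-1,2-dione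
Product: 18 tert-butyl 3-[(1S,4R,6S)-4-[(tert-butyldimethylsilyl)oxy]-2-[1-hydroxy-2-methoxy-4-oxo-3-(propan-2-yl)cyclobut-2-en-1-yl]-1-methyl-6-(prop-1-en-2-yl)cyclohex-2-en-1-yl]propanoate (both carbinol epimers), via alkenyllithium 17 (not isolated)
Conditions: t-BuLi (2.1 equiv), THF/Et2O, −100 °C; then 16, −100 → −78 °C; NH4Cl (aq.) at −78 °C
Reagents that add atoms: none
Why: Iodine–lithium exchange at −100 °C outruns attack on the tert-butyl ester; the alkenyllithium adds to the carbonyl of 16 that is not part of the vinylogous ester (the one next to C–OMe), which forms C9–C11 and fixes the later order O, OMe, i-Pr, O; the new carbinol centre is formed without control and is erased in step 11, and the cold quench prevents alkoxide-accelerated ring opening.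

Step 9
Reactants: 18 tert-butyl 3-[(1S,4R,6S)-4-[(tert-butyldimethylsilyl)oxy]-2-[1-hydroxy-2-methoxy-4-oxo-3-(propan-2-yl)cyclobut-2-en-1-yl]-1-methyl-6-(prop-1-en-2-yl)cyclohex-2-en-1-yl]propanoate
Product: 19 tert-butyl 3-[(1S,4R,6S)-4-hydroxy-2-[1-hydroxy-2-methoxy-4-oxo-3-(propan-2-yl)cyclobut-2-en-1-yl]-1-methyl-6-(prop-1-en-2-yl)cyclohex-2-en-1-yl]propanoate (both carbinol epimers)
Conditions: HF·pyridine, pyridine, THF, 0 °C → rt
Reagents that add atoms: none
Why: Fluoride cleavage of the allylic silyl ether; pyridine buffering keeps the acid-labile 4-hydroxy-3-methoxycyclobutenone from ionising.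

Step 10
Reactants: 19 tert-butyl 3-[(1S,4R,6S)-4-hydroxy-2-[1-hydroxy-2-methoxy-4-oxo-3-(propan-2-yl)cyclobut-2-en-1-yl]-1-methyl-6-(prop-1-en-2-yl)cyclohex-2-en-1-yl]propanoate
Product: 20 tert-butyl 3-[(1S,6S)-2-[1-hydroxy-2-methoxy-4-oxo-3-(propan-2-yl)cyclobut-2-en-1-yl]-1-methyl-4-oxo-6-(prop-1-en-2-yl)cyclohex-2-en-1-yl]propanoate (both carbinol epimers)
Conditions: MnO2 (activated, excess), CH2Cl2, rt
Reagents that add atoms: none
Why: MnO2 oxidises only the allylic secondary alcohol, since the tertiary cyclobutenol cannot be oxidised; this installs the C7 ketone before any hydroquinone exists and erases the relay stereocentre at C7.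

Step 11
Reactants: 20 tert-butyl 3-[(1S,6S)-2-[1-hydroxy-2-methoxy-4-oxo-3-(propan-2-yl)cyclobut-2-en-1-yl]-1-methyl-4-oxo-6-(prop-1-en-2-yl)cyclohex-2-en-1-yl]propanoate
Product: 23 tert-butyl 3-[(1S,2S)-5,8-dihydroxy-7-methoxy-1-methyl-4-oxo-6-(propan-2-yl)-2-(prop-1-en-2-yl)-1,2,3,4-tetrahydronaphthalen-1-yl]propanoate, via dienylketene 21 (not isolated), via cyclohexadienone 22 (not isolated)
Conditions: toluene (degassed, dilute), 110 °C, argon
Reagents that add atoms: none
Why: This is a Moore rearrangement, the thermal ring expansion of a 4-alkenyl-4-hydroxycyclobutenone to a hydroquinone, which is the closest known reaction type and is established for cycloalkenyl substituents. Heating opens the four-membered ring by conrotatory 4π electrocyclic cleavage of the C11–C14 bond to give the dienylketene 21. Ring C is then closed by a disrotatory 6π electrocyclisation that forms the C8–C14 bond (22), and enolisation of the doubly activated C8–H gives the aromatic hydroquinone. The selectivity the step needs is torquoselectivity: the hydroxyl donor on C11 rotates outward, which turns the C8=C9 alkene inward next to the ketene and keeps that hydroxyl group from lactonising the ketene. Regiochemistry is not in question, because the connectivity of 20 already places C14–OH next to C8, i-Pr on C13, OMe on C12 and C11–OH next to C9. No stereocentre is created: the uncontrolled carbinol centre and the transient C8 centre are erased, so both carbinol epimers converge, and C5 and C10 carry no enolisable hydrogen and are untouched. The C7 ketone makes the final tautomerisation fast and gives the C14–OH to C7=O hydrogen bond that should protect the product from air oxidation, and degassed solvent covers the rest.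

Step 12
Reactants: 23 tert-butyl 3-[(1S,2S)-5,8-dihydroxy-7-methoxy-1-methyl-4-oxo-6-(propan-2-yl)-2-(prop-1-en-2-yl)-1,2,3,4-tetrahydronaphthalen-1-yl]propanoate
Product: 24 3-[(1S,2S)-5,8-dihydroxy-7-methoxy-1-methyl-4-oxo-6-(propan-2-yl)-2-(prop-1-en-2-yl)-1,2,3,4-tetrahydronaphthalen-1-yl]propanoic acid
Conditions: TMSOTf, 2,6-lutidine, CH2Cl2, 0 °C; then citric acid (aq.), THF, rt, argon
Reagents that add atoms: none
Why: Silyl triflate-mediated cleavage of the tert-butyl ester (alkyl–oxygen fission, loss of isobutene) under buffered non-protic conditions that spare the isopropenyl group; mild aqueous acid then removes the transient silyl groups from the acid, the phenols and any silyl enol ether.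

## Compound list

1 | (R)-(−)-carvone, (5R)-2-methyl-5-(prop-1-en-2-yl)cyclohex-2-en-1-one | CC1=CC[C@H](CC1=O)C(C)=C | starting material
2 | (5R)-5-(1-hydroperoxy-1-methoxyethyl)-2-methylcyclohex-2-en-1-one (both epimers at the peroxy carbon) | CC1=CC[C@H](CC1=O)C(C)(OC)OO | intermediate
3 | (1R)-4-methyl-5-oxocyclohex-3-en-1-yl acetate | CC1=CC[C@H](CC1=O)OC(C)=O | intermediate
4 | (5R)-5-hydroxy-2-methylcyclohex-2-en-1-one | CC1=CC[C@H](CC1=O)O | intermediate
5 | (5R)-5-[(tert-butyldimethylsilyl)oxy]-2-methylcyclohex-2-en-1-one | CC1=CC[C@H](CC1=O)O[Si](C)(C)C(C)(C)C | intermediate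
6 | tert-butyldimethyl{[(1R,5S)-4-methyl-5-(prop-1-en-2-yl)-3-[(trimethylsilyl)oxy]cyclohex-3-en-1-yl]oxy}silane | C=C(C)[C@@H]1C[C@@H](O[Si](C)(C)C(C)(C)C)CC(O[Si](C)(C)C)=C1C | intermediate
7 | (3R,5R)-5-[(tert-butyldimethylsilyl)oxy]-2-methyl-3-(prop-1-en-2-yl)cyclohexan-1-one (both C2 epimers) | C=C(C)[C@@H]1C[C@@H](O[Si](C)(C)C(C)(C)C)CC(=O)C1C | intermediate
8 | tert-butyl acrylate (tert-butyl prop-2-enoate) | C=CC(=O)OC(C)(C)C | starting material
9 | (3R,5R)-N-benzyl-5-[(tert-butyldimethylsilyl)oxy]-2-methyl-3-(prop-1-en-2-yl)cyclohexan-1-imine (both C2 epimers, in equilibrium with its enamine tautomers) | C=C(C)[C@@H]1C[C@@H](O[Si](C)(C)C(C)(C)C)CC(=NCc2ccccc2)C1C | intermediate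
10 | tert-butyl 3-[(1S,2S,4R)-6-(benzylimino)-4-[(tert-butyldimethylsilyl)oxy]-1-methyl-2-(prop-1-en-2-yl)cyclohexyl]propanoate | C=C(C)[C@@H]1C[C@@H](O[Si](C)(C)C(C)(C)C)CC(=NCc2ccccc2)[C@@]1(C)CCC(=O)OC(C)(C)C | intermediate
11 | tert-butyl 3-[(1S,2S,4R)-4-[(tert-butyldimethylsilyl)oxy]-1-methyl-6-oxo-2-(prop-1-en-2-yl)cyclohexyl]propanoate | C=C(C)[C@@H]1C[C@@H](O[Si](C)(C)C(C)(C)C)CC(=O)[C@@]1(C)CCC(=O)OC(C)(C)C | intermediate
12 | N-(tert-butyldimethylsilyl) hydrazone of 11, tert-butyl 3-[(1S,2S,4R)-4-[(tert-butyldimethylsilyl)oxy]-6-[(tert-butyldimethylsilyl)hydrazinylidene]-1-methyl-2-(prop-1-en-2-yl)cyclohexyl]propanoate | C=C(C)[C@@H]1C[C@@H](O[Si](C)(C)C(C)(C)C)CC(=NN[Si](C)(C)C(C)(C)C)[C@@]1(C)CCC(=O)OC(C)(C)C | intermediate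
13 | tert-butyl 3-[(1S,4R,6S)-4-[(tert-butyldimethylsilyl)oxy]-2-iodo-1-methyl-6-(prop-1-en-2-yl)cyclohex-2-en-1-yl]propanoate | C=C(C)[C@@H]1C[C@@H](O[Si](C)(C)C(C)(C)C)C=C(I)[C@@]1(C)CCC(=O)OC(C)(C)C | intermediate
14 | dimethyl squarate, 3,4-dimethoxycyclobut-3-ene-1,2-dione | COC1=C(OC)C(=O)C1=O | starting material
15 | 4-hydroxy-2,3-dimethoxy-4-(propan-2-yl)cyclobut-2-en-1-one (present as its lithium alkoxide) | COC1=C(OC)C(O)(C(C)C)C1=O | intermediate
16 | 3-methoxy-4-(propan-2-yl)cyclobut-3-ene-1,2-dione | COC1=C(C(C)C)C(=O)C1=O | intermediate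
17 | tert-butyl 3-[(1S,4R,6S)-4-[(tert-butyldimethylsilyl)oxy]-2-lithio-1-methyl-6-(prop-1-en-2-yl)cyclohex-2-en-1-yl]propanoate | C=C(C)[C@@H]1C[C@@H](O[Si](C)(C)C(C)(C)C)C=C([Li])[C@@]1(C)CCC(=O)OC(C)(C)C | intermediate
18 | tert-butyl 3-[(1S,4R,6S)-4-[(tert-butyldimethylsilyl)oxy]-2-[1-hydroxy-2-methoxy-4-oxo-3-(propan-2-yl)cyclobut-2-en-1-yl]-1-methyl-6-(prop-1-en-2-yl)cyclohex-2-en-1-yl]propanoate (both carbinol epimers) | C=C(C)[C@@H]1C[C@@H](O[Si](C)(C)C(C)(C)C)C=C(C2(O)C(OC)=C(C(C)C)C2=O)[C@@]1(C)CCC(=O)OC(C)(C)C | intermediate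
19 | tert-butyl 3-[(1S,4R,6S)-4-hydroxy-2-[1-hydroxy-2-methoxy-4-oxo-3-(propan-2-yl)cyclobut-2-en-1-yl]-1-methyl-6-(prop-1-en-2-yl)cyclohex-2-en-1-yl]propanoate (both carbinol epimers) | C=C(C)[C@@H]1C[C@@H](O)C=C(C2(O)C(OC)=C(C(C)C)C2=O)[C@@]1(C)CCC(=O)OC(C)(C)C | intermediate
20 | tert-butyl 3-[(1S,6S)-2-[1-hydroxy-2-methoxy-4-oxo-3-(propan-2-yl)cyclobut-2-en-1-yl]-1-methyl-4-oxo-6-(prop-1-en-2-yl)cyclohex-2-en-1-yl]propanoate (both carbinol epimers) | C=C(C)[C@@H]1CC(=O)C=C(C2(O)C(OC)=C(C(C)C)C2=O)[C@@]1(C)CCC(=O)OC(C)(C)C | intermediate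
21 | tert-butyl 3-[(1S,6S)-2-[(1Z)-1-hydroxy-2-methoxy-4-oxo-3-(propan-2-yl)buta-1,3-dien-1-yl]-1-methyl-4-oxo-6-(prop-1-en-2-yl)cyclohex-2-en-1-yl]propanoate (dienylketene) | C=C(C)[C@@H]1CC(=O)C=C(/C(O)=C(OC)\C(C(C)C)=C=O)[C@@]1(C)CCC(=O)OC(C)(C)C | intermediate
22 | tert-butyl 3-[(1S,2S)-8-hydroxy-7-methoxy-1-methyl-4,5-dioxo-6-(propan-2-yl)-2-(prop-1-en-2-yl)-1,2,3,4,4a,5-hexahydronaphthalen-1-yl]propanoate (both C4a epimers) | C=C(C)[C@@H]1CC(=O)C2C(=O)C(C(C)C)=C(OC)C(O)=C2[C@@]1(C)CCC(=O)OC(C)(C)C | intermediate
23 | tert-butyl 3-[(1S,2S)-5,8-dihydroxy-7-methoxy-1-methyl-4-oxo-6-(propan-2-yl)-2-(prop-1-en-2-yl)-1,2,3,4-tetrahydronaphthalen-1-yl]propanoate | C=C(C)[C@@H]1CC(=O)c2c(O)c(C(C)C)c(OC)c(O)c2[C@@]1(C)CCC(=O)OC(C)(C)C | intermediate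
24 | 3-[(1S,2S)-5,8-dihydroxy-7-methoxy-1-methyl-4-oxo-6-(propan-2-yl)-2-(prop-1-en-2-yl)-1,2,3,4-tetrahydronaphthalen-1-yl]propanoic acid (CNP0249049.1) | C=C(C)[C@@H]1CC(=O)c2c(O)c(C(C)C)c(OC)c(O)c2[C@@]1(C)CCC(=O)O | target

## Step count and least certain steps

Total: 12 steps. Longest linear sequence: 11 steps (steps 1–6 and 8–12); step 7 is a one-step side branch.

**Step 11 (key step).** The ring closure may be slow because the alkene terminus C8 carries the C7 acyl group and sits next to a quaternary centre. A long-lived ketene can then be intercepted by adventitious nucleophiles, and the product can be oxidised by air during isolation. The fallback sets out from 18 and moves the aromatisation ahead of the C7 oxidation. Heating 18 in toluene at 110 °C, followed by Ag2O in the same flask, should give the C7-silyloxy quinone F1. HF·pyridine gives the C7-hydroxy quinone F2, Dess–Martin periodinane gives the 7-oxo quinone F3, and Na2S2O4 (aq.)/EtOAc reduces the quinone ring to the hydroquinone. The route is rejoined at 23. This fallback also bypasses steps 9 and 10.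

**Step 8.** The alkenyllithium may be acylated intramolecularly by the ester (Parham-type closure of a five-membered ketone), or may deprotonate the isopropyl group of 16 instead of adding. The fallback sets out from 13 and removes the electrophile before metalation. TMSOTf/2,6-lutidine and aqueous work-up give the iodo acid F4. With t-BuLi (3.1 equiv, −100 °C) its lithium carboxylate is exchanged and added to 16 to give the adduct acid F5. HF·pyridine gives the diol acid F6 and MnO2 the enone acid F7, which on heating as in step 11 gives the target directly. The route is rejoined at 24 and step 12 is not needed.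

**Step 5.** The enamine may alkylate at C8 instead of the hindered C10, react slowly, or lose silanol by β-elimination on prolonged warming. The fallback sets out from 6, which is isolated instead of hydrolysed, and uses the regiospecific enolate. MeLi (THF, 0 °C) followed by allyl bromide gives the allyl ketone F8, again by attack anti to isopropenyl. 9-BBN followed by NaBO3 hydroborates only the monosubstituted alkene and gives the primary alcohol F9. TEMPO/PhI(OAc)2 in aqueous MeCN gives the keto acid F10, and tert-butyl 2,2,2-trichloroacetimidate esterifies it. The route is rejoined at 11.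

**Step 6.** Condensation at the ketone next to a quaternary carbon may stall, and the cationic stage of the iodination may trigger a 1,2-shift from C10 or loss of the silyloxy group. The fallback sets out from 11 and goes through the enolate. KHMDS and N-(5-chloropyridin-2-yl)triflimide at −78 °C give the enol triflate F11. Me3SnSnMe3, Pd(PPh3)4 and LiCl in THF at 60 °C give the alkenylstannane F12, and I2 in CH2Cl2 at 0 °C replaces tin by iodine. The route is rejoined at 13.

**Step 2 (and the base treatment that ends step 1).** E1cB loss of acetate from the β-acyloxy enone followed by tautomerisation to a phenol would destroy the material. The fallback sets out from 3 and postpones the deacetylation until the enone is gone. The conjugate addition of step 4 is run on 3 to give the acetoxy ketone F13, in which loss of acetate no longer leads to an aromatic ring. HCl in MeOH at 0 °C gives the hydroxy ketone F14, and TBSCl/imidazole silylates it. The route is rejoined at 7.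

## Further compounds

F1 | step 11 | tert-butyl 3-[(1S,2S,4R)-4-[(tert-butyldimethylsilyl)oxy]-7-methoxy-1-methyl-5,8-dioxo-6-(propan-2-yl)-2-(prop-1-en-2-yl)-1,2,3,4,5,8-hexahydronaphthalen-1-yl]propanoate | C=C(C)[C@@H]1C[C@@H](O[Si](C)(C)C(C)(C)C)C2=C(C(=O)C(OC)=C(C(C)C)C2=O)[C@@]1(C)CCC(=O)OC(C)(C)C
F2 | step 11 | tert-butyl 3-[(1S,2S,4R)-4-hydroxy-7-methoxy-1-methyl-5,8-dioxo-6-(propan-2-yl)-2-(prop-1-en-2-yl)-1,2,3,4,5,8-hexahydronaphthalen-1-yl]propanoate | C=C(C)[C@@H]1C[C@@H](O)C2=C(C(=O)C(OC)=C(C(C)C)C2=O)[C@@]1(C)CCC(=O)OC(C)(C)C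
F3 | step 11 | tert-butyl 3-[(1S,2S)-7-methoxy-1-methyl-4,5,8-trioxo-6-(propan-2-yl)-2-(prop-1-en-2-yl)-1,2,3,4,5,8-hexahydronaphthalen-1-yl]propanoate | C=C(C)[C@@H]1CC(=O)C2=C(C(=O)C(OC)=C(C(C)C)C2=O)[C@@]1(C)CCC(=O)OC(C)(C)C
F4 | step 8 | 3-[(1S,4R,6S)-4-[(tert-butyldimethylsilyl)oxy]-2-iodo-1-methyl-6-(prop-1-en-2-yl)cyclohex-2-en-1-yl]propanoic acid | C=C(C)[C@@H]1C[C@@H](O[Si](C)(C)C(C)(C)C)C=C(I)[C@@]1(C)CCC(=O)O
F5 | step 8 | 3-[(1S,4R,6S)-4-[(tert-butyldimethylsilyl)oxy]-2-[1-hydroxy-2-methoxy-4-oxo-3-(propan-2-yl)cyclobut-2-en-1-yl]-1-methyl-6-(prop-1-en-2-yl)cyclohex-2-en-1-yl]propanoic acid (both carbinol epimers) | C=C(C)[C@@H]1C[C@@H](O[Si](C)(C)C(C)(C)C)C=C(C2(O)C(OC)=C(C(C)C)C2=O)[C@@]1(C)CCC(=O)O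
F6 | step 8 | 3-[(1S,4R,6S)-4-hydroxy-2-[1-hydroxy-2-methoxy-4-oxo-3-(propan-2-yl)cyclobut-2-en-1-yl]-1-methyl-6-(prop-1-en-2-yl)cyclohex-2-en-1-yl]propanoic acid (both carbinol epimers) | C=C(C)[C@@H]1C[C@@H](O)C=C(C2(O)C(OC)=C(C(C)C)C2=O)[C@@]1(C)CCC(=O)O
F7 | step 8 | 3-[(1S,6S)-2-[1-hydroxy-2-methoxy-4-oxo-3-(propan-2-yl)cyclobut-2-en-1-yl]-1-methyl-4-oxo-6-(prop-1-en-2-yl)cyclohex-2-en-1-yl]propanoic acid (both carbinol epimers) | C=C(C)[C@@H]1CC(=O)C=C(C2(O)C(OC)=C(C(C)C)C2=O)[C@@]1(C)CCC(=O)O
F8 | step 5 | (2S,3S,5R)-5-[(tert-butyldimethylsilyl)oxy]-2-methyl-2-(prop-2-en-1-yl)-3-(prop-1-en-2-yl)cyclohexan-1-one | C=C(C)[C@@H]1C[C@@H](O[Si](C)(C)C(C)(C)C)CC(=O)[C@@]1(C)CC=C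
F9 | step 5 | (2S,3S,5R)-5-[(tert-butyldimethylsilyl)oxy]-2-(3-hydroxypropyl)-2-methyl-3-(prop-1-en-2-yl)cyclohexan-1-one | C=C(C)[C@@H]1C[C@@H](O[Si](C)(C)C(C)(C)C)CC(=O)[C@@]1(C)CCCO
F10 | step 5 | 3-[(1S,2S,4R)-4-[(tert-butyldimethylsilyl)oxy]-1-methyl-6-oxo-2-(prop-1-en-2-yl)cyclohexyl]propanoic acid | C=C(C)[C@@H]1C[C@@H](O[Si](C)(C)C(C)(C)C)CC(=O)[C@@]1(C)CCC(=O)O
F11 | step 6 | tert-butyl 3-[(1S,4R,6S)-4-[(tert-butyldimethylsilyl)oxy]-1-methyl-6-(prop-1-en-2-yl)-2-[(trifluoromethanesulfonyl)oxy]cyclohex-2-en-1-yl]propanoate | C=C(C)[C@@H]1C[C@@H](O[Si](C)(C)C(C)(C)C)C=C(OS(=O)(=O)C(F)(F)F)[C@@]1(C)CCC(=O)OC(C)(C)C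
F12 | step 6 | tert-butyl 3-[(1S,4R,6S)-4-[(tert-butyldimethylsilyl)oxy]-1-methyl-6-(prop-1-en-2-yl)-2-(trimethylstannyl)cyclohex-2-en-1-yl]propanoate | C=C(C)[C@@H]1C[C@@H](O[Si](C)(C)C(C)(C)C)C=C([Sn](C)(C)C)[C@@]1(C)CCC(=O)OC(C)(C)C
F13 | step 2 | (1R,3R)-4-methyl-5-oxo-3-(prop-1-en-2-yl)cyclohexyl acetate (both C4 epimers) | C=C(C)[C@@H]1C[C@@H](OC(C)=O)CC(=O)C1C
F14 | step 2 | (3R,5R)-5-hydroxy-2-methyl-3-(prop-1-en-2-yl)cyclohexan-1-one (both C2 epimers) | C=C(C)[C@@H]1C[C@@H](O)CC(=O)C1C
A1 | alternative 1 | 4-[2,5-bis(benzyloxy)-3-methoxy-4-(propan-2-yl)phenyl]-7-methoxy-4-methyl-7-oxo-3-(prop-1-en-2-yl)heptanoic acid, configured at C5 and C10 as in 24 | C=C(C)[C@H](CC(=O)O)[C@](C)(CCC(=O)OC)c1cc(OCc2ccccc2)c(C(C)C)c(OC)c1OCc1ccccc1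
A2 | alternative 2 | 12-methoxy-3,7-dioxoabieta-8,11,13-triene-11,14-diyl diacetate (5α-H, 10β-methyl) | CC(C)c1c(OC)c(OC(C)=O)c2c(c1OC(C)=O)C(=O)C[C@H]1C(C)(C)C(=O)CC[C@]21C
A3 | alternative 2 | ring-A ε-lactone of A2 (oxygen inserted between C3 and C4) | CC(C)c1c(OC)c(OC(C)=O)c2c(c1OC(C)=O)C(=O)C[C@H]1C(C)(C)OC(=O)CC[C@]21C
A4 | alternative 3 | tert-butyl 3-[(1R,6S)-1-methyl-4-oxo-6-(prop-1-en-2-yl)cyclohex-2-en-1-yl]propanoate | C=C(C)[C@@H]1CC(=O)C=C[C@@]1(C)CCC(=O)OC(C)(C)C
A5 | alternative 3 | 4-methoxy-5-(phenylsulfonyl)-3-(propan-2-yl)furan-2(5H)-one | CC(C)C1=C(OC)C(S(=O)(=O)c2ccccc2)OC1=O
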